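**Strategy**

The vicinal bromochloride of ring B is a masked trisubstituted alkene, so the bond between the CHBr carbon (C2) and the C(CH3)Cl carbon (C3) is made as a C=C by ring-closing olefin metathesis. In one operation this closes ring B onto the quaternary carbon C6 and creates the spiro[5.5] skeleton with the alkene exactly where anti, Markovnikov addition of BrCl will later place both halogens. The precursor is a 5,5-dimethylcyclohex-2-enone (ring A) whose C6 carries an allyl and a 3-methylbut-3-enyl arm, set by palladium-catalysed decarboxylative asymmetric allylation. The step exploits the 1,2-relationship Br–C2/C3(CH3)–Cl next to the C6 spiro centre.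

Key step: step 5

Remark: atoms are named by chamigrene numbering (ring B = C1–C6 with C2 = CHBr, C3 = C(CH3)Cl, C6 = spiro carbon; ring A = C6–C11 with C7 = C(=CH2), C8 = C=O, C9 = CH=, C10 = CBr, C11 = C(CH3)2); compounds 1 and 3 are taken as purchasable, and temporary stereocentres that are erased later carry no stereo mark in the SMILES.

**Route**

Step 1
Reactants: 1 4-bromo-2-methylbut-1-ene
Product: 2 4-iodo-2-methylbut-1-ene
Conditions: NaI, acetone, reflux
Reagents that add atoms: sodium iodide, [Na+].[I-]
Why: Finkelstein SN2 exchange at an unhindered primary carbon, driven by precipitation of NaBr from acetone.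

Step 2
Reactants: 3 5,5-dimethylcyclohex-2-en-1-one; 2 4-iodo-2-methylbut-1-ene
Product: 5 rac-5,5-dimethyl-6-(3-methylbut-3-en-1-yl)cyclohex-2-en-1-one, via lithium dienolate 4 (not isolated)
Conditions: LiN(iPr)2, THF, -78 °C; then 2, DMPU, -78 °C to rt
Reagents that add atoms: none
Why: Kinetic alpha'-deprotonation of the enone gives the cross-conjugated lithium dienolate 4, which is alkylated by the primary iodide in an SN2 enolate alkylation of the kind known for enolate carbons next to a gem-dimethyl group; the new stereocentre forms racemic and is erased in step 3.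

Step 3
Reactants: 5 rac-5,5-dimethyl-6-(3-methylbut-3-en-1-yl)cyclohex-2-en-1-one
Product: 7 allyl 3,3-dimethyl-2-(3-methylbut-3-en-1-yl)cyclohexa-1,5-dien-1-yl carbonate, via lithium dienolate 6 (not isolated)
Conditions: LiN(iPr)2, TMEDA, THF, -78 °C; then allyl chloroformate, -78 to 0 °C
Reagents that add atoms: allyl chloroformate, C=CCOC(Cl)=O
Why: Deprotonation at the only alpha' C–H gives the fully substituted lithium dienolate 6, which the hard chloroformate acylates on oxygen (enol carbonate formation) because its carbon terminus is flanked by a quaternary carbon.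

Step 4
Reactants: 7 allyl 3,3-dimethyl-2-(3-methylbut-3-en-1-yl)cyclohexa-1,5-dien-1-yl carbonate
Product: 8 (6R)-5,5-dimethyl-6-(3-methylbut-3-en-1-yl)-6-(prop-2-en-1-yl)cyclohex-2-en-1-one
Conditions: Pd2(dba)3 (2.5 mol %), (S)-4-tert-butyl-2-{2-[bis(4-(trifluoromethyl)phenyl)phosphanyl]-5-(trifluoromethyl)phenyl}-4,5-dihydro-1,3-oxazole (6 mol %), toluene, 40 °C
Reagents that add atoms: none
Why: Tsuji–Trost decarboxylative asymmetric allylic alkylation, in which oxidative addition of zerovalent palladium, loss of CO2 and inner-sphere bond formation between the allyl ligand and the alpha'-carbon of the dienolate on the face selected by the (S)-phosphinooxazoline ligand should give the (R)-quaternary centre, by analogy with the sense of induction known for 2-alkylcyclohexanone enolates (the mirror-image ligand is used if the sense proves opposite).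

Step 5
Reactants: 8 (6R)-5,5-dimethyl-6-(3-methylbut-3-en-1-yl)-6-(prop-2-en-1-yl)cyclohex-2-en-1-one
Product: 9 (6R)-5,5,9-trimethylspiro[5.5]undeca-2,8-dien-1-one
Conditions: second-generation Grubbs catalyst (H2IMes)(PCy3)Cl2Ru=CHPh (5 mol %), CH2Cl2 (0.005 M), 40 °C
Reagents that add atoms: none
Why: Ring-closing olefin metathesis: the ruthenium benzylidene initiates at the monosubstituted allyl alkene, and the resulting alkylidene undergoes intramolecular [2+2] cycloaddition with the 1,1-disubstituted alkene of the other arm and cycloreversion, which forms C2=C3 and releases ethylene. The closest known reaction type is the ring-closing metathesis of 1,7-dienes hung on a quaternary carbon to give 1-methylcyclohexenes. Ring B is closed as a six-membered carbocycle by alkene–alkylidene metathesis at the methyl-bearing terminus, which at the same time creates the spiro junction at C6. No stereocentre is formed and C6 is untouched; its configuration from step 4 becomes that of the spiro centre, defined relative to the position of the new alkene (C2=C3, methyl on C3). The step needs cyclization over oligomerization and no involvement of the enone; the quaternary carbon (Thorpe–Ingold effect), high dilution and the inertness of the conjugated endocyclic enone C=C towards the ruthenium carbene should secure both. Loss of ethylene makes the closure irreversible, and the unstrained trisubstituted cyclohexene does not reopen.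

Step 6
Reactants: 9 (6R)-5,5,9-trimethylspiro[5.5]undeca-2,8-dien-1-one
Product: 11 (6R)-4-bromo-5,5,9-trimethylspiro[5.5]undeca-2,8-dien-1-one, via silyl dienol ether 10 (not isolated)
Conditions: Me3SiOTf, Et3N, CH2Cl2, 0 °C; then NBS, THF, -78 °C
Reagents that add atoms: N-bromosuccinimide, O=C1CCC(=O)N1Br
Why: With no alpha'-hydrogen left, soft enolization removes a gamma-hydrogen to give the linear silyl dienol ether 10, whose gamma-terminus (C10) is brominated by NBS (vinylogous alpha-halogenation) faster than the trisubstituted alkene of ring B reacts; the CHBr centre forms as a mixture and is erased in step 7.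

Step 7
Reactants: 11 (6R)-4-bromo-5,5,9-trimethylspiro[5.5]undeca-2,8-dien-1-one
Product: 13 (6R)-4-bromo-2-hydroxy-5,5,9-trimethylspiro[5.5]undeca-3,8-dien-1-one, via potassium dienolate 12 (not isolated)
Conditions: KN(SiMe3)2, THF, -78 °C; then 3-phenyl-2-(phenylsulfonyl)oxaziridine, -78 °C; aq NH4Cl
Reagents that add atoms: 3-phenyl-2-(phenylsulfonyl)oxaziridine (Davis oxaziridine), O=S(=O)(c1ccccc1)N1OC1c1ccccc1
Why: Removal of the CHBr hydrogen gives the extended potassium dienolate 12, which attacks the electrophilic oxygen of the oxaziridine with its alpha-carbon C8 (Davis enolate hydroxylation) and so leaves the C=C in the beta,gamma-position as the C9=C10 vinyl bromide; the carbinol centre is uncontrolled and is erased in step 9.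

Step 8
Reactants: 13 (6R)-4-bromo-2-hydroxy-5,5,9-trimethylspiro[5.5]undeca-3,8-dien-1-one
Product: 14 (6S)-4-bromo-5,5,9-trimethyl-1-methylidenespiro[5.5]undeca-3,8-dien-2-ol
Conditions: Ph3P=CH2 (from Ph3PCH3Br and KOtBu, excess), THF, 0 to 40 °C
Reagents that add atoms: methylidenetriphenylphosphorane, C=P(c1ccccc1)(c1ccccc1)c1ccccc1
Why: Wittig methylenation of the C7 ketone, whose hydroxyl is carried as the potassium alkoxide and whose other alpha-carbon is quaternary, so that enolization towards the spiro carbon cannot compete (the descriptor at C6 changes only because the priorities change).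

Step 9
Reactants: 14 (6S)-4-bromo-5,5,9-trimethyl-1-methylidenespiro[5.5]undeca-3,8-dien-2-ol
Product: 15 (6S)-4-bromo-5,5,9-trimethyl-1-methylidenespiro[5.5]undeca-3,8-dien-2-one
Conditions: Dess–Martin periodinane, NaHCO3, CH2Cl2, 0 °C to rt
Reagents that add atoms: none
Why: Dess–Martin oxidation of the doubly allylic secondary alcohol should give the cross-conjugated dienone under buffered, non-basic conditions that leave the vinyl bromide and the other alkenes untouched.

Step 10
Reactants: 15 (6S)-4-bromo-5,5,9-trimethyl-1-methylidenespiro[5.5]undeca-3,8-dien-2-one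
Product: 16 (6S,8S,9S)-4,8-dibromo-9-chloro-5,5,9-trimethyl-1-methylidenespiro[5.5]undec-3-en-2-one
Conditions: Bu4N+ BrCl2- (1.05 equiv), CH2Cl2, -78 to -40 °C, dark
Reagents that add atoms: tetrabutylammonium dichlorobromate, CCCC[N+](CCCC)(CCCC)CCCC.[Cl-].ClBr
Why: Electrophilic anti bromochlorination of the only electron-rich alkene, in which the axial C7 holds its exocyclic CH2 over one face of ring B so that Br+ should add from the opposite face (cis to C11) and chloride then opens the bromonium ion at the tertiary carbon C3 with inversion (Markovnikov), setting C2 and C3 trans as (S,S) with both halogens equatorial.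

**Compound list**

1 | 4-bromo-2-methylbut-1-ene | C=C(C)CCBr | starting material
2 | 4-iodo-2-methylbut-1-ene | C=C(C)CCI | intermediate
3 | 5,5-dimethylcyclohex-2-en-1-one | O=C1C=CCC(C)(C)C1 | starting material
4 | lithium 3,3-dimethylcyclohexa-1,5-dien-1-olate (lithium dienolate of 3) | [Li+].[O-]C1=CC(C)(C)CC=C1 | intermediate
5 | rac-5,5-dimethyl-6-(3-methylbut-3-en-1-yl)cyclohex-2-en-1-one | O=C1C=CCC(C)(C)C1CCC(C)=C | intermediate
6 | lithium 3,3-dimethyl-2-(3-methylbut-3-en-1-yl)cyclohexa-1,5-dien-1-olate (lithium dienolate of 5) | [Li+].[O-]C1=C(CCC(C)=C)C(C)(C)CC=C1 | intermediate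
7 | allyl 3,3-dimethyl-2-(3-methylbut-3-en-1-yl)cyclohexa-1,5-dien-1-yl carbonate | C=CCOC(=O)OC1=C(CCC(C)=C)C(C)(C)CC=C1 | intermediate
8 | (6R)-5,5-dimethyl-6-(3-methylbut-3-en-1-yl)-6-(prop-2-en-1-yl)cyclohex-2-en-1-one | O=C1C=CCC(C)(C)[C@]1(CC=C)CCC(C)=C | intermediate
9 | (6R)-5,5,9-trimethylspiro[5.5]undeca-2,8-dien-1-one | O=C1C=CCC(C)(C)[C@]12CCC(C)=CC2 | intermediate
10 | trimethyl{[(6R)-5,5,9-trimethylspiro[5.5]undeca-1,3,8-trien-1-yl]oxy}silane (silyl dienol ether) | C[Si](C)(C)OC1=CC=CC(C)(C)[C@]12CCC(C)=CC2 | intermediate
11 | (6R)-4-bromo-5,5,9-trimethylspiro[5.5]undeca-2,8-dien-1-one, mixture of epimers at the CHBr carbon | O=C1C=CC(Br)C(C)(C)[C@]12CCC(C)=CC2 | intermediate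
12 | potassium (6R)-4-bromo-5,5,9-trimethylspiro[5.5]undeca-1,3,8-trien-1-olate (potassium dienolate of 11) | [K+].[O-]C1=CC=C(Br)C(C)(C)[C@]12CCC(C)=CC2 | intermediate
13 | (6R)-4-bromo-2-hydroxy-5,5,9-trimethylspiro[5.5]undeca-3,8-dien-1-one, mixture of epimers at the carbinol carbon | O=C1C(O)C=C(Br)C(C)(C)[C@]12CCC(C)=CC2 | intermediate
14 | (6S)-4-bromo-5,5,9-trimethyl-1-methylidenespiro[5.5]undeca-3,8-dien-2-ol, mixture of epimers at the carbinol carbon | C=C1C(O)C=C(Br)C(C)(C)[C@]12CCC(C)=CC2 | intermediate
15 | (6S)-4-bromo-5,5,9-trimethyl-1-methylidenespiro[5.5]undeca-3,8-dien-2-one | C=C1C(=O)C=C(Br)C(C)(C)[C@]12CCC(C)=CC2 | intermediate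
16 | (6S,8S,9S)-4,8-dibromo-9-chloro-5,5,9-trimethyl-1-methylidenespiro[5.5]undec-3-en-2-one | C=C1C(=O)C=C(Br)C(C)(C)[C@]12CC[C@](C)(Cl)[C@@H](Br)C2 | target

**Step count and risks**

Total step count: 10. Longest linear sequence: 10 steps (1 to 16; compound 3 enters in step 2).

Steps most likely to fail:

1. Step 10. The addition may lose facial or regiochemical control: bromine may be delivered to the face of ring B that lies under C7, or chloride may open the bromonium ion in the trans-diaxial sense. Both paths give diastereomeric or regioisomeric dihalides. The fallback sets out from 15 and comes back at 16, and it uses the wrong facial preference instead of fighting it. 15 would be epoxidized on that same face (mCPBA, NaHCO3, CH2Cl2, 0 °C) to (6S,8R,9S)-4-bromo-8,9-epoxy-5,5,9-trimethyl-1-methylidenespiro[5.5]undec-3-en-2-one F1. Aqueous HBr in CHCl3 at 0 °C should open the oxirane at the tertiary carbon in the trans-diaxial, Markovnikov sense to the bromohydrin (6S,8R,9R)-4,9-dibromo-8-hydroxy-5,5,9-trimethyl-1-methylidenespiro[5.5]undec-3-en-2-one F2. SOCl2 (Et2O, 0 °C) then turns the axial hydroxyl into a chlorosulfite that the antiperiplanar bromine expels. The bromonium ion formed in this way lies on the face remote from C7, and chloride should open it at the tertiary carbon to give 16.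

2. Step 7. The bromine-bearing dienolate may decompose, oxygen may be transferred to its gamma-terminus, or the alpha-ketol may isomerize under base. The fallback sets out from 11 and comes back at 14, so it also by-passes step 8. Nucleophilic epoxidation of the enone C=C (t-BuOOH, DBU, CH2Cl2, 0 °C, expected anti to the allylic bromine) would give the epoxy ketone (6R)-4-bromo-2,3-epoxy-5,5,9-trimethylspiro[5.5]undec-8-en-1-one F3. Wittig methylenation (Ph3P=CH2, THF), here on a ketone without a free hydroxyl, would give the vinyl oxirane (6S)-4-bromo-2,3-epoxy-5,5,9-trimethyl-1-methylidenespiro[5.5]undec-8-ene F4. LiNEt2 (Et2O, 0 °C) would then remove the CHBr hydrogen and open the oxirane by beta-elimination, which forms the vinyl bromide and the C8 carbinol of 14 in one operation.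

3. Step 8. Deprotonation and ketol isomerization by the basic ylide may outrun the slow methylenation of the hindered ketone. The fallback sets out from 13 and comes back at 14 by a Peterson sequence. Silylation (Et3SiCl, imidazole, DMF) would give the silyl ether (6R)-4-bromo-5,5,9-trimethyl-2-[(triethylsilyl)oxy]spiro[5.5]undeca-3,8-dien-1-one F5. Addition of the weakly basic reagent from Me3SiCH2Li and CeCl3 (THF, -78 °C) would give the beta-hydroxysilane (6R)-4-bromo-5,5,9-trimethyl-2-[(triethylsilyl)oxy]-1-[(trimethylsilyl)methyl]spiro[5.5]undeca-3,8-dien-1-ol F6. Aqueous HF in MeCN would then effect the Peterson elimination and remove the triethylsilyl group to give 14.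

Further compounds
F1 | step 10 | (6S,8R,9S)-4-bromo-8,9-epoxy-5,5,9-trimethyl-1-methylidenespiro[5.5]undec-3-en-2-one | C=C1C(=O)C=C(Br)C(C)(C)[C@]12CC[C@]3(C)O[C@@H]3C2
F2 | step 10 | (6S,8R,9R)-4,9-dibromo-8-hydroxy-5,5,9-trimethyl-1-methylidenespiro[5.5]undec-3-en-2-one | C=C1C(=O)C=C(Br)C(C)(C)[C@]12CC[C@@](C)(Br)[C@H](O)C2
F3 | step 7 | (6R)-4-bromo-2,3-epoxy-5,5,9-trimethylspiro[5.5]undec-8-en-1-one | O=C1C2OC2C(Br)C(C)(C)[C@]13CCC(C)=CC3
F4 | step 7 | (6S)-4-bromo-2,3-epoxy-5,5,9-trimethyl-1-methylidenespiro[5.5]undec-8-ene | C=C1C2OC2C(Br)C(C)(C)[C@]13CCC(C)=CC3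
F5 | step 8 | (6R)-4-bromo-5,5,9-trimethyl-2-[(triethylsilyl)oxy]spiro[5.5]undeca-3,8-dien-1-one | O=C1C(O[Si](CC)(CC)CC)C=C(Br)C(C)(C)[C@]12CCC(C)=CC2
F6 | step 8 | (6R)-4-bromo-5,5,9-trimethyl-2-[(triethylsilyl)oxy]-1-[(trimethylsilyl)methyl]spiro[5.5]undeca-3,8-dien-1-ol | C[Si](C)(C)CC1(O)C(O[Si](CC)(CC)CC)C=C(Br)C(C)(C)[C@]12CCC(C)=CC2
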